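The earlier runs and the new flask come from a simulation from invented constants; the scatter is artificial.

The question was how much of the electrophile had reacted by 10 h, and what share of the nucleophile stood free rather than protonated.

| flask | electrophile | nucleophile | free base | remark | time |
|---|---|---|---|---|---|
| Friday's | 0.14 M | 0.15 M (fed, over 80 min) | 0.30 M | run made earlier |  |
| Thursday's | 0.22 M | 0.15 M (fed, over 80 min) | 0.30 M | run made earlier |  |
| Wednesday's | 0.10 M | 0.15 M (fed, over 80 min) | 0.45 M | run made earlier |  |
| flask | 0.10 M | 0.150 M (fed, over 80 min) | 0.300 M |  | 10 h |

- Friday's (time / h: electrophile / %, target / %): 1.33: 43.9, 49.7; 2.50: 26.9, 58.8; 4.00: 17.2, 56.8; 5.00: 13.5, 55.1; 6.00: 11.1, 52.7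
- Thursday's (time / h: electrophile / %, target / %): 1.33: 55.9, 39.0; 2.50: 42.7, 45.0; 4.00: 37.1, 42.0; 5.00: 35.9, 41.0; 6.00: 34.4, 39.7
- Wednesday's (time / h: electrophile / %, target / %): 0.500: 76.0, 22.2; 1.50: 28.0, 62.3; 3.00: 10.6, 67.3; 4.00: 6.0, 63.6; 6.00: 3.1, 58.1

(standard deviation of a reading: 0.5 percentage points)

- part of the electrophile that has reacted at 10 h
- share of free nucleophile in free nucleophile and protonated nucleophile together, at 10 h

Each turnover of electrophile + nucleophile → acid set free + target spends one nucleophile, so I counted turnovers. I took N = 1.50, the nucleophile charged per electrophile charged. Thursday's run had N = 0.682, which made nucleophile the limiting reagent, and its reacted part crept from 62.9 % to 65.6 % over the last readings, still under N. Wednesday's run had the flask's N but more free base, 0.45 M against 0.300 M, and had reacted 96.9 % at 6.00 h. So I expected more than that in the flask, given its longer time. But the readings show neither form of the nucleophile, so my count gave no figure for the share.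

The forecast said 98 % and 43 %, the second “poorly determined”.

The flask gave 99.5 % and 34.2 %.

    nucleophile + acid set free ⇌ protonated nucleophile, settled at all times (K = 66000 /M)
    electrophile + nucleophile → acid set free + target (k = 0.820 /M/min)
    nucleophile ⇌ dormant form (K = 2.80, k = 0.0590 /min)
    target ⇌ isomer of the product (K = 1.10, k = 0.00300 /min)
    acid set free + free base ⇌ salt of the base, settled at all times (K = 13000 /M)

With N = 1.50, the flask ended with electrophile at 0.490 % and free nucleophile at 5.86 % of its charge, beside 0.0169 M protonated, and the share stood 8.8 percentage points below the forecast. The neighbouring flask with 0.25 M of electrophile has N = 60.0 %, which is under one, so the count puts the reacted part there. That flask reacted 59.8 %, with nucleophile down to 0.031 % of its charge and electrophile left at 40.2 %.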